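## The problem

The target is an aryltetralin lignan monosulfate. Ring A (C4a to C8a; methoxy groups at C6 and C8, free phenol at C7) is fused to a saturated ring B with three contiguous, all-trans stereocentres (1R,2S,3S). C1 bears the syringyl ring Ar′, C2 the sulfated hydroxymethyl carbon C2a, and C3 the free hydroxymethyl carbon C3a. The two one-carbon arms differ only in the sulfate, so C2a and C3a must stay distinguishable until the sulfate is in place. C1 is doubly benzylic and cannot be corrected once set. C2 can be equilibrated while C2a is at the carboxyl level. C3 cannot be equilibrated unless C3a is a carbonyl group. C1 sits beside the C8 methoxy group; this peri contact pushes Ar′ towards the pseudo-axial position and makes C1 an unreliable relay of configuration to C3. The sulfate monoester is lost in acid, and the two free phenols (para to C1 and to C4) are open to oxidation to quinone methides, so sulfate and phenols are unveiled late. The feature that allows a sigmatropic solution is that C2 and C3 each carry one carbon. If C2a is an ester carbonyl whose oxygen is bound to an allyl unit ending at C3, then C2, C2a, O, CH, CH and C3 form the array of an ester-enolate Claisen rearrangement. Because C2 and C3 are already linked through C1, C8a, C4a and C4, that rearrangement closes ring B across a ten-membered lactone.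

## Retrosynthesis

**32 from 31, and 31 from 28.** The two phenolic O–benzyl bonds are cut last, because hydrogenolysis is harmless to a sulfate salt. One step back, the C3a–OH of 31 is traded for a C3a=C double bond: 31 comes from the (E)-propenyl compound 28 by oxidative cleavage and reduction. The neighbouring option, selective sulfation of a diol, cannot tell two primary alcohols apart. Here C3a stays masked as an alkene while C2a alone is an alcohol, so no protecting group is spent. The forward steps must not epimerise C3 in the short-lived aldehyde.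

**28 from 27, 27 from 26, 26 from 24.** The S–O bond and then the C2a oxidation level are removed: sulfate 28 from alcohol 27, and 27 from methyl ester 26. Ester 26 is the C2 epimer of the methyl ester of acid 24. The forward reaction is base equilibration: with Ar′ and the propenyl group cis on ring B, the ester is axial in the cis,cis isomer and equatorial in the trans,trans isomer.

**24 from 21 (key disconnection).** The C2–C3 bond is cut together with ring B, and the bond between the carboxyl oxygen and the propenyl terminus is restored. The precursor is the benzo-fused ten-membered (Z)-allylic lactone 21.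
- Against cuts at C1–C8a or C3–C4, this one joins two stereocentres in one step and leaves C2a as an acid and C3a as an alkene carbon, so the arms are differentiated by the step itself.
- Lactone 21 has one ring fewer and only two stereocentres.
- The forward reaction must give 2,3-cis, which the tether enforces, and 1,3-cis between Ar′ and the C3 arm. The second demand is not left to C1, because the peri methoxy group favours the transition state that would put the C3 arm trans to Ar′.
- Instead, the lactone carbinol carbon carries an (R)-methyl group. It transfers its chirality to C3 through A(1,3) strain and is excised later with the alkene terminus.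

**21 from 19.** The lactone C–O bond is cut to seco acid 19. This is preferred to closing the medium ring at a C–C bond, because the hydroxy acid is reached by functional-group operations only and acyl activation leaves the carbinol centre untouched. High dilution has to beat dimerisation; the ortho-phenylene unit, the (Z)-alkene and the ester plane help.

**19 from 18, 18 from 17, 17 from 15 and 16.** Acid 19 is the saponified ester 18, whose (Z)-alkene comes from alkyne 17 by semihydrogenation. Cutting the C4–C(sp) bond of 17 gives benzylic bromide 15 and commercial (2R)-but-3-yn-2-ol 16. This puts the carbinol centre in from the chiral pool in one bond and fixes the alkene geometry by syn hydrogenation. The enantiopure carbinol also turns any C1 enantiomer that leaks through into a separable diastereomer of 18 or 21.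

**15 from 14, 14 from 13, 13 from 7 and 12.** Bromide 15 comes from alcohol 14 and silyl ether 13. Cutting the C1–Ar′ bond of 13 gives cinnamate 7 and boronic acid 12. A catalytic asymmetric conjugate addition sets C1, the only stereocentre not made under the control of another. The alkyne is added afterwards, because it would itself accept an aryl–rhodium species. The forward reaction has to cope with a cinnamate flanked by two ortho substituents.

**7 from 5 and 6, and 5 from 1.** The C8a–C1 bond is a Heck disconnection to aryl bromide 5 and methyl acrylate 6. Bromide 5 goes back through 4, 3 and 2 to syringaldehyde 1. The aldehyde carbon becomes C4, and the bromine enters at the only free, activated position, the future C8a. The oxygenation pattern of ring A, with the methoxy group peri to C1, is therefore fixed by the starting material.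

**12 from 9, and 9 from 8.** The C–B bond is cut to aryl bromide 9, the benzyl ether of 4-bromo-2,6-dimethoxyphenol 8.

## Roads not taken

**Alternative 1:** Phenolate ipso attack followed by a dienone–phenol shift.
- Cut: the C1–C8a bond, reached indirectly through a C1–C4a bond.
- Forward step: mild base frees the Ar′ phenol, loss of a C1 acetate gives a para-quinone methide, and the ring A phenolate attacks it through C4a (para to its oxygen) to give spirodienone A1. An acid-promoted 1,2-shift of C1 from C4a to C8a would then expand the five-membered ring to ring B.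
- Merits: it follows the quinone methide reactivity of this lignan class and needs only carbonate in methanol. C2 and C3 are set in an open chain where trans is easy. The arms are differentiated by protecting groups, which is as good as in the chosen plan.
- Weak points: ring B needs two events. In the second, C1 and C4 compete to migrate, and C4 migration gives the wrong oxygenation pattern. The C1–C4a bond of A1 lies next to a para-hydroxyaryl group and can reopen to the quinone methide, so C1 may epimerise. The dimethoxydienone is a doubly vinylogous ester and a reluctant substrate for the shift.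
- Comparison: this road avoids a medium ring and a kinetic 1,3-relationship, and is better there. The chosen plan sets against it that the C8a–C1 bond exists from the Heck step on, so ring A regiochemistry is never in question, and that C1 is set by a catalyst.

**Alternative 2:** Aroyl radical 6-endo closure.
- Cut: the C3–C4 bond.
- Forward step: an aroyl radical at C4, released from an acyl selenide by (Me3Si)3SiH and AIBN, adds to C3 of an α-substituted acrylate and gives keto ester A2 after hydrogen transfer and equilibration.
- Merits: no strained ring has to be built. In A2, C2 is α to the ester and C3 α to the ketone, so both can be corrected thermodynamically. In this respect it is better than the chosen plan, where C3 must be right kinetically.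
- Weak points: 6-endo addition must beat 5-exo attack at C2. The C4 carbonyl is an extra oxygen that has to be removed later in the presence of the ester-derived arm. The claim that the all-trans isomer is the thermodynamic sink is weakest for this target, because the C8 methoxy group favours isomers with Ar′ pseudo-axial. Stoichiometric selenium and silane are needed.
- Comparison: the chosen plan answers with chirality transfer of predictable sense to C3, thermodynamic correction at C2 only, and no deoxygenation.

**Alternative 3:** Enzymatic desymmetrisation of a cyclobutanone.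
- Cut: none of the skeletal bonds; the key step forms the C3a–O bond.
- Forward step: a flavin-dependent Baeyer–Villiger monooxygenase (NADPH recycled, O2) inserts oxygen into one of the two enantiotopic ring bonds of prochiral cyclobutanone A3 and gives lactone A4. Trans-selective hydroxyalkylation at C2 and acid-mediated closure of C1–C8a would follow.
- Merits: A4 is the classical lignan building block. The later steps are the best-precedented way to 1,2-trans aryltetralins, and the symmetric ring A makes the closure regiochemically unambiguous. On precedent and probably on step count this road is safer than the chosen plan.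
- Weak points: the key step sets one stereocentre and builds no ring or skeletal bond. It needs enzyme and cofactor handling at high dilution. Reducing the lactone gives a diol, so placing the sulfate costs extra operations. Acid closure puts the benzyl ethers at risk.
- Comparison: the chosen plan offers one step that makes ring B, the C2–C3 bond and two stereocentres, and that leaves C2a and C3a at different oxidation levels for direct, site-specific sulfation.

Key step: step 15

Assumption: the target is drawn as the free hydrogen sulfate; the sulfate is carried as its sodium salt from step 18 on and protonated only in the last operation.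

Assumption: the sense of the rhodium step is taken from the usual model for (E)-enoates, in which (S)-BINAP delivers the aryl group to the si face at C-alpha; for cinnamate 7 this gives (R) at C1.

## Route

Step 1
Reactants: 1 syringaldehyde
Product: 2 4-(benzyloxy)-3,5-dimethoxybenzaldehyde
Conditions: BnBr, K2CO3, DMF, 60 °C
Reagents that add atoms: benzyl bromide, BrCc1ccccc1
Why: Williamson ether synthesis on an acidic, flanked phenol; the benzyl ether lasts until the final hydrogenolysis.

Step 2
Reactants: 2 benzyl ether
Product: 3 4-(benzyloxy)-2-bromo-3,5-dimethoxybenzaldehyde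
Conditions: NBS, MeCN, rt
Reagents that add atoms: N-bromosuccinimide, O=C1CCC(=O)N1Br
Why: Electrophilic aromatic bromination; the two equivalent free positions are activated ortho and para by methoxy groups, so one bromine should enter next to the formyl group, as is usual for 3,4,5-trialkoxybenzaldehydes. The bromine marks the future C8a.

Step 3
Reactants: 3 bromo aldehyde
Product: 4 [4-(benzyloxy)-2-bromo-3,5-dimethoxyphenyl]methanol
Conditions: NaBH4, MeOH–THF, 0 °C
Reagents that add atoms: none
Why: Borohydride reduction of the aldehyde; a free formyl group would later trap the rhodium enolate of step 8 in an aldol closure, so the C4 carbon is taken to the alcohol level now.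

Step 4
Reactants: 4 benzylic alcohol
Product: 5 {[4-(benzyloxy)-2-bromo-3,5-dimethoxyphenyl]methoxy}(tert-butyl)dimethylsilane
Conditions: TBSCl, imidazole, DMF, rt
Reagents that add atoms: tert-butyldimethylsilyl chloride, CC(C)(C)[Si](C)(C)Cl
Why: Silylation of a primary alcohol; the silyl ether prevents oxa-Michael closure of an ortho-hydroxymethyl cinnamate and survives the basic steps 5 and 8.

Step 5
Reactants: 5 aryl bromide; 6 methyl acrylate
Product: 7 methyl (2E)-3-[3-(benzyloxy)-6-({[tert-butyl(dimethyl)silyl]oxy}methyl)-2,4-dimethoxyphenyl]prop-2-enoate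
Conditions: Pd(OAc)2, P(t-Bu)3·HBF4, Cy2NMe, dioxane, 100 °C
Reagents that add atoms: none
Why: Heck reaction; the bulky, electron-rich phosphine is chosen for an electron-rich bromide with two ortho substituents, and syn insertion followed by syn β-hydride elimination gives the (E)-cinnamate. This makes the C8a–C1 bond.

Step 6
Reactants: 8 4-bromo-2,6-dimethoxyphenol
Product: 9 2-(benzyloxy)-5-bromo-1,3-dimethoxybenzene
Conditions: BnBr, K2CO3, DMF, 60 °C
Reagents that add atoms: benzyl bromide, BrCc1ccccc1
Why: Williamson ether synthesis, as in step 1.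

Step 7
Reactants: 9 aryl bromide
Product: 12 [4-(benzyloxy)-3,5-dimethoxyphenyl]boronic acid, via aryllithium 10 (not isolated), via lithium aryltriisopropoxyborate 11 (not isolated)
Conditions: n-BuLi, THF, −78 °C; B(OiPr)3, −78 °C to rt; aq. HCl
Reagents that add atoms: triisopropyl borate, CC(C)OB(OC(C)C)OC(C)C; water, O
Why: Bromine–lithium exchange, borylation and hydrolysis; at −78 °C the exchange is much faster than any attack on the benzyl ether.

Step 8
Reactants: 7 cinnamate; 12 boronic acid
Product: 13 methyl (3R)-3-[4-(benzyloxy)-3,5-dimethoxyphenyl]-3-[3-(benzyloxy)-6-({[tert-butyl(dimethyl)silyl]oxy}methyl)-2,4-dimethoxyphenyl]propanoate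
Conditions: [RhCl(C2H4)2]2, (S)-BINAP, KOH (cat.), dioxane–H2O (10:1), 60 °C
Reagents that add atoms: none
Why: Rhodium-catalysed asymmetric conjugate addition of an arylboronic acid (Hayashi–Miyaura reaction): transmetalation gives an aryl–rhodium species, which adds across the enoate, and water releases the product. The (S)-BINAP complex should select the si face at C-alpha of the (E)-enoate, which sets (R) at C1. The boronic acid is used in excess against protodeboronation.

Step 9
Reactants: 13 silyl ether
Product: 14 methyl (3R)-3-[4-(benzyloxy)-3,5-dimethoxyphenyl]-3-[3-(benzyloxy)-6-(hydroxymethyl)-2,4-dimethoxyphenyl]propanoate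
Conditions: Bu4NF, AcOH, THF, 0 °C to rt
Reagents that add atoms: none
Why: Fluoride-induced desilylation; acetic acid buffers the alkoxide so that it does not attack the ester, and acidic methanol is avoided because the alkoxy-substituted benzylic alcohol would ionise.

Step 10
Reactants: 14 benzylic alcohol
Product: 15 methyl (3R)-3-[4-(benzyloxy)-3,5-dimethoxyphenyl]-3-[3-(benzyloxy)-6-(bromomethyl)-2,4-dimethoxyphenyl]propanoate
Conditions: CBr4, PPh3, CH2Cl2, 0 °C
Reagents that add atoms: carbon tetrabromide, BrC(Br)(Br)Br
Why: Appel reaction; the neutral, cold conditions should keep the alkoxy-substituted benzylic bromide from ionising towards the electron-rich Ar′ ring. The bromide is used at once.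

Step 11
Reactants: 15 benzylic bromide; 16 (2R)-but-3-yn-2-ol
Product: 17 methyl (3R)-3-[4-(benzyloxy)-3,5-dimethoxyphenyl]-3-{3-(benzyloxy)-6-[(4R)-4-hydroxypent-2-yn-1-yl]-2,4-dimethoxyphenyl}propanoate
Conditions: CuI (cat.), Cs2CO3, Bu4NI (cat.), MeCN, rt
Reagents that add atoms: none
Why: Alkylation of a copper acetylide by a benzylic halide (sp–sp3 coupling); the carbonate base is too weak to touch the ester or to isomerise the skipped aryl alkyne to an allene. The carbinol centre is not involved and stays (R).

Step 12
Reactants: 17 alkynol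
Product: 18 methyl (3R)-3-[4-(benzyloxy)-3,5-dimethoxyphenyl]-3-{3-(benzyloxy)-6-[(2Z,4R)-4-hydroxypent-2-en-1-yl]-2,4-dimethoxyphenyl}propanoate
Conditions: H2 (1 atm), Pd/CaCO3 (Pb-poisoned), quinoline, EtOAc, rt
Reagents that add atoms: none
Why: Lindlar semihydrogenation; syn addition of hydrogen on the poisoned surface gives the (Z)-alkene and leaves the benzyl ethers alone.

Step 13
Reactants: 18 hydroxy ester
Product: 19 (3R)-3-[4-(benzyloxy)-3,5-dimethoxyphenyl]-3-{3-(benzyloxy)-6-[(2Z,4R)-4-hydroxypent-2-en-1-yl]-2,4-dimethoxyphenyl}propanoic acid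
Conditions: LiOH, THF–MeOH–H2O, rt; then aq. HCl to pH 3
Reagents that add atoms: lithium hydroxide, [Li+].[OH-]
Why: Saponification; C1 is β to the carbonyl and cannot epimerise.

Step 14
Reactants: 19 seco acid
Product: 21 (1R,5R,6Z)-11-(benzyloxy)-1-[4-(benzyloxy)-3,5-dimethoxyphenyl]-10,12-dimethoxy-5-methyl-1,2,5,8-tetrahydro-3H-4-benzoxecin-3-one (ten-membered lactone: C8a carries C1H(Ar′)–C2H2–C2a(=O)–O, C4a carries C4H2–CH=CH–CH(CH3)–O), via mixed anhydride 20 (not isolated)
Conditions: 2,4,6-Cl3C6H2COCl, Et3N, THF, rt; then slow addition to DMAP, PhMe, 80 °C (high dilution)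
Reagents that add atoms: none
Why: Yamaguchi macrolactonisation; the acid is activated as the mixed anhydride and acylates the secondary allylic alcohol with retention at the carbinol carbon. The ortho-phenylene unit, the (Z)-alkene and the ester plane remove three rotors, which should help closure over dimerisation.

Step 15
Reactants: 21 ten-membered lactone
Product: 24 (1R,2S,3R)-7-(benzyloxy)-1-[4-(benzyloxy)-3,5-dimethoxyphenyl]-6,8-dimethoxy-3-[(1E)-prop-1-en-1-yl]-1,2,3,4-tetrahydronaphthalene-2-carboxylic acid (carboxyl, propenyl and Ar′ all cis), via silyl ketene acetal 22 (not isolated), via trimethylsilyl ester 23 (not isolated)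
Conditions: KN(SiMe3)2, Me3SiCl, Et3N, THF–PhMe, −78 °C; then 80 °C; 1 M HCl work-up
Reagents that add atoms: none
Why: KN(SiMe3)2 removes a C2 proton of 21 in the presence of Me3SiCl, and the enolate is trapped on oxygen as the cyclic silyl ketene acetal 22, whose in-ring C2=C2a bond can only hold C1 and the ring oxygen cis. On warming, C2, C2a, O, the carbinol carbon, the alkene CH and C3 reorganise in a suprafacial [3,3] shift of the Ireland–Claisen type; the closest known reaction type is the ring contraction of macrocyclic allylic lactones to 2-alkenylcycloalkanecarboxylic acids. Ring B closes by transannular six-membered ring formation, with the new C2–C3 bond as the fusion bond of a bicyclic, boat-like transition state, while the ten-membered ring is lost with the C–O bond. C3 is controlled by the carbinol stereocentre: its hydrogen eclipses the (Z)-alkene to avoid A(1,3) strain against C4, so the C–O bond and the incoming C2 lie on one face only, which for the (R)-carbinol gives (3R) and an (E)-propenyl group. C2 is controlled by the tether: the link C1–C8a–C4a–C4 can span the two termini only if the carboxyl carbon and the propenyl carbon end up cis on ring B, so 23 and 24 are 2,3-cis. The selectivity the step needs is 1,3-cis between Ar′ and the C3 arm; C1 alone would not secure it, because Ar′ prefers the pseudo-axial position beside the C8 methoxy group, and the A(1,3)-enforced chirality transfer is there to override that preference. Heating pays for the less comfortable pseudo-equatorial Ar′, and the acid work-up hydrolyses the silyl ester.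

Step 16
Reactants: 24 all-cis acid
Product: 26 methyl (1R,2R,3R)-7-(benzyloxy)-1-[4-(benzyloxy)-3,5-dimethoxyphenyl]-6,8-dimethoxy-3-[(1E)-prop-1-en-1-yl]-1,2,3,4-tetrahydronaphthalene-2-carboxylate (ester trans to Ar′ and to propenyl), via all-cis methyl ester 25 (not isolated)
Conditions: Me3SiCHN2, PhMe–MeOH, 0 °C; then NaOMe, MeOH, 60 °C
Reagents that add atoms: (trimethylsilyl)diazomethane, C[Si](C)(C)C=[N+]=[N-]
Why: Esterification, then equilibration at C2 through the ester enolate. With Ar′ and the propenyl group cis and pseudo-equatorial, the ester is axial in 25 and equatorial in 26, so the trans,trans ester should dominate; any cis ester left would be resubmitted. C1 and C3 have no acidic hydrogen.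

Step 17
Reactants: 26 trans,trans ester
Product: 27 [(1R,2R,3R)-7-(benzyloxy)-1-[4-(benzyloxy)-3,5-dimethoxyphenyl]-6,8-dimethoxy-3-[(1E)-prop-1-en-1-yl]-1,2,3,4-tetrahydronaphthalen-2-yl]methanol
Conditions: LiAlH4, THF, 0 °C
Reagents that add atoms: none
Why: Hydride reduction of the ester to the primary alcohol; this locks C2 and leaves C2a–OH as the only hydroxyl group in the molecule.

Step 18
Reactants: 27 alcohol
Product: 28 sodium [(1R,2R,3R)-7-(benzyloxy)-1-[4-(benzyloxy)-3,5-dimethoxyphenyl]-6,8-dimethoxy-3-[(1E)-prop-1-en-1-yl]-1,2,3,4-tetrahydronaphthalen-2-yl]methyl sulfate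
Conditions: SO3·pyridine, pyridine, rt; then aq. NaHCO3
Reagents that add atoms: sulfur trioxide–pyridine complex, O=S(=O)([O-])[n+]1ccccc1; sodium hydrogen carbonate, [Na+].OC([O-])=O
Why: O-sulfation of a primary alcohol with the amine–SO3 complex; the phenols are benzylated and C3a is still an alkene carbon, so only C2a can be sulfated. The monoester anion is inert to the oxidant, hydride and hydrogen that follow.

Step 19
Reactants: 28 propenyl sulfate
Product: 31 sodium [(1R,2S,3S)-7-(benzyloxy)-1-[4-(benzyloxy)-3,5-dimethoxyphenyl]-3-(hydroxymethyl)-6,8-dimethoxy-1,2,3,4-tetrahydronaphthalen-2-yl]methyl sulfate, via diol 29 (not isolated), via aldehyde 30 (not isolated)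
Conditions: OsO4 (cat.), NaIO4, 2,6-lutidine, dioxane–H2O, rt; filter and concentrate briefly; then NaBH4, MeOH, 0 °C
Reagents that add atoms: osmium tetroxide, O=[Os](=O)(=O)=O; sodium periodate, [Na+].[O-]I(=O)(=O)=O
Why: Lemieux–Johnson cleavage (dihydroxylation, then periodate scission) removes the carbinol-derived carbons and leaves C3a as the aldehyde, which is reduced at once. Buffering with 2,6-lutidine and the immediate reduction protect C3, now α to a formyl group, from epimerisation.

Step 20
Reactants: 31 dibenzyl ether
Product: 32 [(1R,2S,3S)-7-hydroxy-1-(4-hydroxy-3,5-dimethoxyphenyl)-3-(hydroxymethyl)-6,8-dimethoxy-1,2,3,4-tetrahydronaphthalen-2-yl]methyl hydrogen sulfate (target)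
Conditions: H2 (1 atm), Pd/C, MeOH–H2O, rt; then HCl (1 equiv), 0 °C, desalting on C18
Reagents that add atoms: none
Why: Hydrogenolysis of the two aryl benzyl ethers; the sulfate salt, the diarylmethine C1–H and the primary alcohol are not affected. Protonation is left to the end because the free hydrogen sulfate is the least stable form.

## Compound list

1 | syringaldehyde (4-hydroxy-3,5-dimethoxybenzaldehyde) | COc1cc(C=O)cc(OC)c1O | starting material
2 | 4-(benzyloxy)-3,5-dimethoxybenzaldehyde | COc1cc(C=O)cc(OC)c1OCc1ccccc1 | intermediate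
3 | 4-(benzyloxy)-2-bromo-3,5-dimethoxybenzaldehyde | COc1cc(C=O)c(Br)c(OC)c1OCc1ccccc1 | intermediate
4 | [4-(benzyloxy)-2-bromo-3,5-dimethoxyphenyl]methanol | COc1cc(CO)c(Br)c(OC)c1OCc1ccccc1 | intermediate
5 | {[4-(benzyloxy)-2-bromo-3,5-dimethoxyphenyl]methoxy}(tert-butyl)dimethylsilane | COc1cc(CO[Si](C)(C)C(C)(C)C)c(Br)c(OC)c1OCc1ccccc1 | intermediate
6 | methyl acrylate | C=CC(=O)OC | starting material
7 | methyl (2E)-3-[3-(benzyloxy)-6-({[tert-butyl(dimethyl)silyl]oxy}methyl)-2,4-dimethoxyphenyl]prop-2-enoate | COC(=O)/C=C/c1c(CO[Si](C)(C)C(C)(C)C)cc(OC)c(OCc2ccccc2)c1OC | intermediate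
8 | 4-bromo-2,6-dimethoxyphenol | COc1cc(Br)cc(OC)c1O | starting material
9 | 2-(benzyloxy)-5-bromo-1,3-dimethoxybenzene | COc1cc(Br)cc(OC)c1OCc1ccccc1 | intermediate
10 | [4-(benzyloxy)-3,5-dimethoxyphenyl]lithium (not isolated) | [Li]c1cc(OC)c(OCc2ccccc2)c(OC)c1 | intermediate
11 | lithium [4-(benzyloxy)-3,5-dimethoxyphenyl]tri(propan-2-yloxy)borate (not isolated) | [Li+].CC(C)O[B-](OC(C)C)(OC(C)C)c1cc(OC)c(OCc2ccccc2)c(OC)c1 | intermediate
12 | [4-(benzyloxy)-3,5-dimethoxyphenyl]boronic acid | COc1cc(B(O)O)cc(OC)c1OCc1ccccc1 | intermediate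
13 | methyl (3R)-3-[4-(benzyloxy)-3,5-dimethoxyphenyl]-3-[3-(benzyloxy)-6-({[tert-butyl(dimethyl)silyl]oxy}methyl)-2,4-dimethoxyphenyl]propanoate | COc1cc([C@@H](CC(=O)OC)c2c(CO[Si](C)(C)C(C)(C)C)cc(OC)c(OCc3ccccc3)c2OC)cc(OC)c1OCc1ccccc1 | intermediate
14 | methyl (3R)-3-[4-(benzyloxy)-3,5-dimethoxyphenyl]-3-[3-(benzyloxy)-6-(hydroxymethyl)-2,4-dimethoxyphenyl]propanoate | COc1cc([C@@H](CC(=O)OC)c2c(CO)cc(OC)c(OCc3ccccc3)c2OC)cc(OC)c1OCc1ccccc1 | intermediate
15 | methyl (3R)-3-[4-(benzyloxy)-3,5-dimethoxyphenyl]-3-[3-(benzyloxy)-6-(bromomethyl)-2,4-dimethoxyphenyl]propanoate | COc1cc([C@@H](CC(=O)OC)c2c(CBr)cc(OC)c(OCc3ccccc3)c2OC)cc(OC)c1OCc1ccccc1 | intermediate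
16 | (2R)-but-3-yn-2-ol | C[C@@H](O)C#C | starting material
17 | methyl (3R)-3-[4-(benzyloxy)-3,5-dimethoxyphenyl]-3-{3-(benzyloxy)-6-[(4R)-4-hydroxypent-2-yn-1-yl]-2,4-dimethoxyphenyl}propanoate | COc1cc([C@@H](CC(=O)OC)c2c(CC#C[C@@H](C)O)cc(OC)c(OCc3ccccc3)c2OC)cc(OC)c1OCc1ccccc1 | intermediate
18 | methyl (3R)-3-[4-(benzyloxy)-3,5-dimethoxyphenyl]-3-{3-(benzyloxy)-6-[(2Z,4R)-4-hydroxypent-2-en-1-yl]-2,4-dimethoxyphenyl}propanoate | COc1cc([C@@H](CC(=O)OC)c2c(C/C=C\[C@@H](C)O)cc(OC)c(OCc3ccccc3)c2OC)cc(OC)c1OCc1ccccc1 | intermediate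
19 | (3R)-3-[4-(benzyloxy)-3,5-dimethoxyphenyl]-3-{3-(benzyloxy)-6-[(2Z,4R)-4-hydroxypent-2-en-1-yl]-2,4-dimethoxyphenyl}propanoic acid | COc1cc([C@@H](CC(=O)O)c2c(C/C=C\[C@@H](C)O)cc(OC)c(OCc3ccccc3)c2OC)cc(OC)c1OCc1ccccc1 | intermediate
20 | mixed anhydride of acid 19 and 2,4,6-trichlorobenzoic acid (not isolated) | COc1cc([C@@H](CC(=O)OC(=O)c2c(Cl)cc(Cl)cc2Cl)c2c(C/C=C\[C@@H](C)O)cc(OC)c(OCc3ccccc3)c2OC)cc(OC)c1OCc1ccccc1 | intermediate
21 | (1R,5R,6Z)-11-(benzyloxy)-1-[4-(benzyloxy)-3,5-dimethoxyphenyl]-10,12-dimethoxy-5-methyl-1,2,5,8-tetrahydro-3H-4-benzoxecin-3-one | COc1cc([C@H]2CC(=O)O[C@H](C)/C=C\Cc3cc(OC)c(OCc4ccccc4)c(OC)c32)cc(OC)c1OCc1ccccc1 | intermediate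
22 | trimethylsilyl ketene acetal of lactone 21, C1 cis to the ring oxygen (not isolated) | COc1cc([C@H]2/C=C(O[Si](C)(C)C)\O[C@H](C)/C=C\Cc3cc(OC)c(OCc4ccccc4)c(OC)c32)cc(OC)c1OCc1ccccc1 | intermediate
23 | trimethylsilyl (1R,2S,3R)-7-(benzyloxy)-1-[4-(benzyloxy)-3,5-dimethoxyphenyl]-6,8-dimethoxy-3-[(1E)-prop-1-en-1-yl]-1,2,3,4-tetrahydronaphthalene-2-carboxylate (not isolated) | COc1cc([C@@H]2c3c(cc(OC)c(OCc4ccccc4)c3OC)C[C@H](/C=C/C)[C@@H]2C(=O)O[Si](C)(C)C)cc(OC)c1OCc1ccccc1 | intermediate
24 | (1R,2S,3R)-7-(benzyloxy)-1-[4-(benzyloxy)-3,5-dimethoxyphenyl]-6,8-dimethoxy-3-[(1E)-prop-1-en-1-yl]-1,2,3,4-tetrahydronaphthalene-2-carboxylic acid | COc1cc([C@@H]2c3c(cc(OC)c(OCc4ccccc4)c3OC)C[C@H](/C=C/C)[C@@H]2C(=O)O)cc(OC)c1OCc1ccccc1 | intermediate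
25 | methyl (1R,2S,3R)-7-(benzyloxy)-1-[4-(benzyloxy)-3,5-dimethoxyphenyl]-6,8-dimethoxy-3-[(1E)-prop-1-en-1-yl]-1,2,3,4-tetrahydronaphthalene-2-carboxylate (not isolated) | COc1cc([C@@H]2c3c(cc(OC)c(OCc4ccccc4)c3OC)C[C@H](/C=C/C)[C@@H]2C(=O)OC)cc(OC)c1OCc1ccccc1 | intermediate
26 | methyl (1R,2R,3R)-7-(benzyloxy)-1-[4-(benzyloxy)-3,5-dimethoxyphenyl]-6,8-dimethoxy-3-[(1E)-prop-1-en-1-yl]-1,2,3,4-tetrahydronaphthalene-2-carboxylate | COc1cc([C@@H]2c3c(cc(OC)c(OCc4ccccc4)c3OC)C[C@H](/C=C/C)[C@H]2C(=O)OC)cc(OC)c1OCc1ccccc1 | intermediate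
27 | [(1R,2R,3R)-7-(benzyloxy)-1-[4-(benzyloxy)-3,5-dimethoxyphenyl]-6,8-dimethoxy-3-[(1E)-prop-1-en-1-yl]-1,2,3,4-tetrahydronaphthalen-2-yl]methanol | COc1cc([C@@H]2c3c(cc(OC)c(OCc4ccccc4)c3OC)C[C@H](/C=C/C)[C@H]2CO)cc(OC)c1OCc1ccccc1 | intermediate
28 | sodium [(1R,2R,3R)-7-(benzyloxy)-1-[4-(benzyloxy)-3,5-dimethoxyphenyl]-6,8-dimethoxy-3-[(1E)-prop-1-en-1-yl]-1,2,3,4-tetrahydronaphthalen-2-yl]methyl sulfate | COc1cc([C@@H]2c3c(cc(OC)c(OCc4ccccc4)c3OC)C[C@H](/C=C/C)[C@H]2COS(=O)(=O)[O-])cc(OC)c1OCc1ccccc1.[Na+] | intermediate
29 | sodium [(1R,2S,3S)-7-(benzyloxy)-1-[4-(benzyloxy)-3,5-dimethoxyphenyl]-3-(1,2-dihydroxypropyl)-6,8-dimethoxy-1,2,3,4-tetrahydronaphthalen-2-yl]methyl sulfate, side-chain carbinol centres unassigned (not isolated) | COc1cc([C@@H]2c3c(cc(OC)c(OCc4ccccc4)c3OC)C[C@H](C(O)C(C)O)[C@H]2COS(=O)(=O)[O-])cc(OC)c1OCc1ccccc1.[Na+] | intermediate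
30 | sodium [(1R,2S,3S)-7-(benzyloxy)-1-[4-(benzyloxy)-3,5-dimethoxyphenyl]-3-formyl-6,8-dimethoxy-1,2,3,4-tetrahydronaphthalen-2-yl]methyl sulfate (not isolated) | COc1cc([C@@H]2c3c(cc(OC)c(OCc4ccccc4)c3OC)C[C@H](C=O)[C@H]2COS(=O)(=O)[O-])cc(OC)c1OCc1ccccc1.[Na+] | intermediate
31 | sodium [(1R,2S,3S)-7-(benzyloxy)-1-[4-(benzyloxy)-3,5-dimethoxyphenyl]-3-(hydroxymethyl)-6,8-dimethoxy-1,2,3,4-tetrahydronaphthalen-2-yl]methyl sulfate | COc1cc([C@@H]2c3c(cc(OC)c(OCc4ccccc4)c3OC)C[C@H](CO)[C@H]2COS(=O)(=O)[O-])cc(OC)c1OCc1ccccc1.[Na+] | intermediate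
32 | [(1R,2S,3S)-7-hydroxy-1-(4-hydroxy-3,5-dimethoxyphenyl)-3-(hydroxymethyl)-6,8-dimethoxy-1,2,3,4-tetrahydronaphthalen-2-yl]methyl hydrogen sulfate | COc1cc([C@@H]2c3c(cc(OC)c(O)c3OC)C[C@H](CO)[C@H]2COS(=O)(=O)O)cc(OC)c1O | target

## Step count and least certain steps

Total step count: 20. Longest linear sequence: 18 steps (steps 1 to 5 and 8 to 20); steps 6 and 7 make boronic acid 12.

**Step 15 (key step).**
- What may go wrong: the rearrangement may be slow, because the transannular transition state has to hold Ar′ pseudo-equatorial beside the C8 methoxy group (or pseudo-axial against the C3 arm). While the ketene acetal waits, it can fragment to a ketene and an allylic alkoxide or be silylated on carbon.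
- A second failure is stereochemical leakage through the conformer with the carbinol methyl group turned inward. This would give the C3 epimer, recognisable by a (Z)-propenyl group.
- Fallback: make the C2–C3 bond by intramolecular anti SN2′ alkylation of the ester enolate, a 6-exo-trig closure of a known type. C3 is again dictated by the carbinol centre, now of opposite configuration because the nucleophile enters anti to the leaving group. The fallback sets out from bromide 15. Coupling with commercial (2S)-but-3-yn-2-ol as in step 11 would give methyl (3R)-3-[4-(benzyloxy)-3,5-dimethoxyphenyl]-3-{3-(benzyloxy)-6-[(4S)-4-hydroxypent-2-yn-1-yl]-2,4-dimethoxyphenyl}propanoate F1. Semihydrogenation as in step 12 would give the (2Z,4S)-allylic alcohol F2, and ClP(O)(OEt)2 with pyridine and DMAP the allylic diethyl phosphate F3. KN(SiMe3)2 in THF at −78 to 0 °C should then close ring B to the 3-[(1E)-prop-1-enyl]tetralin-2-carboxylate F4 as a mixture at C2. NaOMe in methanol as in step 16 brings it back to the route at ester 26.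

**Step 14 (macrolactonisation).**
- What may go wrong: intermolecular acylation may outrun ring closure and give the diolide and oligomers, because the ten-membered ring is strained and the activated acid is long-lived at high dilution.
- Fallback: close the ring at the alkene by ring-closing metathesis instead of at the ester. From bromide 15, Stille coupling with Bu3SnCH=CH2 and Pd(PPh3)4 would give the allylarene methyl ester F5, and LiOH the allylarene acid F6. Esterification with commercial (2R)-but-3-en-2-ol (EDC·HCl, DMAP) would give the (2R)-but-3-en-2-yl ester F7. The second-generation Grubbs catalyst RuCl2(H2IMes)(PCy3)(=CHPh) in dilute toluene should close it with loss of ethene, and the fallback returns at lactone 21. The (Z)-alkene is the geometry that a benzo-fused ten-membered ring should accept.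

**Step 8 (conjugate addition).**
- What may go wrong: insertion into a cinnamate flanked by two ortho substituents may be slow, so protodeboronation of 12 takes over and conversion stalls. The same crowding may weaken face selection.
- Fallback: auxiliary-controlled conjugate addition of an aryl copper reagent. From cinnamate 7, LiOH would give the cinnamic acid F8. Activation with t-BuCOCl and Et3N and acylation of lithiated (4S)-4-phenyl-1,3-oxazolidin-2-one would give the N-enoyl imide F9. The aryl Grignard reagent F10, made from bromide 9 and magnesium, would be added with CuBr·SMe2 in THF at −40 °C to give the adduct F11. Attack anti to the phenyl group of the chelated s-cis imide should set (R) at C1. NaOMe in methanol releases the auxiliary and returns to the route at ester 13.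

## Further compounds

F1 | step 15 | methyl (3R)-3-[4-(benzyloxy)-3,5-dimethoxyphenyl]-3-{3-(benzyloxy)-6-[(4S)-4-hydroxypent-2-yn-1-yl]-2,4-dimethoxyphenyl}propanoate | COc1cc([C@@H](CC(=O)OC)c2c(CC#C[C@H](C)O)cc(OC)c(OCc3ccccc3)c2OC)cc(OC)c1OCc1ccccc1
F2 | step 15 | methyl (3R)-3-[4-(benzyloxy)-3,5-dimethoxyphenyl]-3-{3-(benzyloxy)-6-[(2Z,4S)-4-hydroxypent-2-en-1-yl]-2,4-dimethoxyphenyl}propanoate | COc1cc([C@@H](CC(=O)OC)c2c(C/C=C\[C@H](C)O)cc(OC)c(OCc3ccccc3)c2OC)cc(OC)c1OCc1ccccc1
F3 | step 15 | methyl (3R)-3-[4-(benzyloxy)-3,5-dimethoxyphenyl]-3-{3-(benzyloxy)-6-[(2Z,4S)-4-[(diethoxyphosphoryl)oxy]pent-2-en-1-yl]-2,4-dimethoxyphenyl}propanoate | COc1cc([C@@H](CC(=O)OC)c2c(C/C=C\[C@H](C)OP(=O)(OCC)OCC)cc(OC)c(OCc3ccccc3)c2OC)cc(OC)c1OCc1ccccc1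
F4 | step 15 | methyl (1R,3R)-7-(benzyloxy)-1-[4-(benzyloxy)-3,5-dimethoxyphenyl]-6,8-dimethoxy-3-[(1E)-prop-1-en-1-yl]-1,2,3,4-tetrahydronaphthalene-2-carboxylate, mixture of C2 epimers | COc1cc([C@@H]2c3c(cc(OC)c(OCc4ccccc4)c3OC)C[C@H](/C=C/C)C2C(=O)OC)cc(OC)c1OCc1ccccc1
F5 | step 14 | methyl (3R)-3-[4-(benzyloxy)-3,5-dimethoxyphenyl]-3-[3-(benzyloxy)-2,4-dimethoxy-6-(prop-2-en-1-yl)phenyl]propanoate | COc1cc([C@@H](CC(=O)OC)c2c(CC=C)cc(OC)c(OCc3ccccc3)c2OC)cc(OC)c1OCc1ccccc1
F6 | step 14 | (3R)-3-[4-(benzyloxy)-3,5-dimethoxyphenyl]-3-[3-(benzyloxy)-2,4-dimethoxy-6-(prop-2-en-1-yl)phenyl]propanoic acid | COc1cc([C@@H](CC(=O)O)c2c(CC=C)cc(OC)c(OCc3ccccc3)c2OC)cc(OC)c1OCc1ccccc1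
F7 | step 14 | (2R)-but-3-en-2-yl (3R)-3-[4-(benzyloxy)-3,5-dimethoxyphenyl]-3-[3-(benzyloxy)-2,4-dimethoxy-6-(prop-2-en-1-yl)phenyl]propanoate | COc1cc([C@@H](CC(=O)O[C@H](C)C=C)c2c(CC=C)cc(OC)c(OCc3ccccc3)c2OC)cc(OC)c1OCc1ccccc1
F8 | step 8 | (2E)-3-[3-(benzyloxy)-6-({[tert-butyl(dimethyl)silyl]oxy}methyl)-2,4-dimethoxyphenyl]prop-2-enoic acid | OC(=O)/C=C/c1c(CO[Si](C)(C)C(C)(C)C)cc(OC)c(OCc2ccccc2)c1OC
F9 | step 8 | (4S)-3-[(2E)-3-[3-(benzyloxy)-6-({[tert-butyl(dimethyl)silyl]oxy}methyl)-2,4-dimethoxyphenyl]prop-2-enoyl]-4-phenyl-1,3-oxazolidin-2-one | O=C(/C=C/c1c(CO[Si](C)(C)C(C)(C)C)cc(OC)c(OCc2ccccc2)c1OC)N1[C@@H](c2ccccc2)COC1=O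
F10 | step 8 | [4-(benzyloxy)-3,5-dimethoxyphenyl]magnesium bromide | COc1cc([Mg]Br)cc(OC)c1OCc1ccccc1
F11 | step 8 | (4S)-3-[(3R)-3-[4-(benzyloxy)-3,5-dimethoxyphenyl]-3-[3-(benzyloxy)-6-({[tert-butyl(dimethyl)silyl]oxy}methyl)-2,4-dimethoxyphenyl]propanoyl]-4-phenyl-1,3-oxazolidin-2-one | COc1cc([C@@H](CC(=O)N2[C@@H](c3ccccc3)COC2=O)c2c(CO[Si](C)(C)C(C)(C)C)cc(OC)c(OCc3ccccc3)c2OC)cc(OC)c1OCc1ccccc1
A1 | alternative 1 | 1-aryl-7,9-dimethoxyspiro[4.5]deca-6,9-dien-8-one with C2 silyloxymethyl and C3 benzyloxymethyl arms, Ar′ trans to the C2 arm | COC1=CC2(C=C(OC)C1=O)C[C@H](COCc1ccccc1)[C@@H](CO[Si](C)(C)C(C)(C)C)[C@@H]2c1cc(OC)c(O)c(OC)c1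
A2 | alternative 2 | methyl 1-aryl-3-(benzyloxymethyl)-4-oxotetralin-2-carboxylate, all-trans | COc1cc([C@@H]2c3c(cc(OC)c(OCc4ccccc4)c3OC)C(=O)[C@H](COCc3ccccc3)[C@H]2C(=O)OC)cc(OC)c1OCc1ccccc1
A3 | alternative 3 | 3-[4-(benzyloxy)-3,5-dimethoxybenzyl]cyclobutan-1-one | COc1cc(CC2CC(=O)C2)cc(OC)c1OCc1ccccc1
A4 | alternative 3 | (4S)-4-[4-(benzyloxy)-3,5-dimethoxybenzyl]dihydrofuran-2(3H)-one | COc1cc(C[C@@H]2COC(=O)C2)cc(OC)c1OCc1ccccc1
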